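**Assumptions:** CID49831946 is taken exactly as the given SMILES, which is the (3S,6E) isomer. Numbers are given to substrates, building blocks, intermediates and the target; stoichiometric reagents are identified by name and SMILES inside each step. TBS = tert-butyldimethylsilyl.

## Retrosynthetic overview

1. Target ⇐ buffered fluoride removal of three aryl TBS ethers; the C6=C7 (E)-styrene ⇐ olefin cross-metathesis of an (S)-hept-6-en-3-yl acetate with 4-(TBSO)styrene.
2. C4–C5 bond ⇐ Cu-catalysed allyl Grignard opening of (R)-2-(2-arylethyl)oxirane at its terminal carbon.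
3. Epoxide ⇐ (R)-chlorohydrin ⇐ ketoreductase reduction of an α-chloroketone, which sets the only stereocentre.
4. Chloroketone ⇐ Weinreb amide + LiCH2Cl ⇐ 3-(3,4-dihydroxyphenyl)propanoic acid; styrene partner ⇐ 4-hydroxybenzaldehyde.
5. Rings: none is constructed. Both benzene rings are purchased; the only ring made is the transient oxirane (step 5), opened in step 6.

## Route

**Step 1**
Reactants: 1, 3-(3,4-dihydroxyphenyl)propanoic acid
Product: 2, 3-[3,4-bis(TBSO)phenyl]propanoic acid
Conditions: TBSCl (3.5 eq), imidazole, DMF, rt; then AcOH/THF/H2O (3:1:1), rt, 1 h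
Reagents that add atoms: tert-butyldimethylsilyl chloride, CC(C)(C)[Si](C)(C)Cl
Why: Imidazole-promoted silylation caps both phenols as fluoride-labile aryl TBS ethers, and the transient silyl ester is hydrolysed selectively by mild aqueous acid, which aryl TBS ethers tolerate.

**Step 2**
Reactants: 2, 3-[3,4-bis(TBSO)phenyl]propanoic acid
Product: 3, 3-[3,4-bis(TBSO)phenyl]-N-methoxy-N-methylpropanamide
Conditions: MeNH(OMe)·HCl, EDC·HCl, HOBt, i-Pr2NEt, CH2Cl2, 0 °C → rt
Reagents that add atoms: N,O-dimethylhydroxylamine hydrochloride, CNOC.Cl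
Why: Carbodiimide/HOBt amide coupling gives the Weinreb amide under neutral conditions that do not touch the aryl silyl ethers.

**Step 3**
Reactants: 3, the Weinreb amide
Product: 4, 4-[3,4-bis(TBSO)phenyl]-1-chlorobutan-2-one
Conditions: ICH2Cl (2 eq), MeLi·LiBr (1.8 eq), THF, −78 °C; then sat. aq. NH4Cl
Reagents that add atoms: chloroiodomethane, ClCI
Why: In situ chloromethyllithium (carbenoid homologation) adds once to the Weinreb amide because the chelated tetrahedral intermediate survives until quench, giving the α-chloroketone.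

**Step 4**
Reactants: 4, the α-chloroketone
Product: 5, (2R)-4-[3,4-bis(TBSO)phenyl]-1-chlorobutan-2-ol
Conditions: ketoreductase (Prelog-selective, NADP(H)-dependent, chosen from a commercial panel), NADP+ (cat.), i-PrOH (15% v/v), 0.1 M phosphate buffer pH 7.0, 1 mM MgSO4, DMSO or toluene cosolvent, 30 °C
Reagents that add atoms: none (hydride from i-PrOH via NADPH)
Why: Biocatalytic asymmetric ketone reduction: the ketoreductase places the small CH2Cl and the long arylethyl chain in different pockets and delivers hydride to one carbonyl face, creating the only stereocentre as (R), typically in >99% ee for α-chloroketones.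

**Step 5**
Reactants: 5, the (R)-chlorohydrin
Product: 6, (2R)-2-{2-[3,4-bis(TBSO)phenyl]ethyl}oxirane
Conditions: NaH (1.1 eq), THF, 0 °C, 30 min
Reagents that add atoms: none
Why: Intramolecular Williamson etherification (3-exo-tet SN2 at the primary C–Cl) leaves the stereogenic C–O bond intact, so configuration is retained, and the short, cold, aprotic conditions spare the aryl silyl ethers.

**Step 6**
Reactants: 6, the (R)-epoxide
Product: 7, (3S)-1-[3,4-bis(TBSO)phenyl]hept-6-en-3-ol
Conditions: allylMgCl (1.5 eq), CuI (10 mol%), THF, −40 → −20 °C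
Reagents that add atoms: allylmagnesium chloride, C=CC[Mg]Cl
Why: Copper-catalysed SN2 epoxide opening by the Grignard occurs at the unsubstituted terminal carbon, so the stereocentre is untouched; the descriptor changes from R to S only because the CIP priorities change.

**Step 7**
Reactants: 7, the (S)-alcohol
Product: 8, (3S)-1-[3,4-bis(TBSO)phenyl]hept-6-en-3-yl acetate
Conditions: Ac2O, pyridine, DMAP (cat.), CH2Cl2, 0 °C → rt
Reagents that add atoms: acetic anhydride, CC(=O)OC(C)=O
Why: DMAP-catalysed O-acylation of the only free hydroxyl proceeds with retention, since no C–O bond is broken.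

**Step 8**
Reactants: 9, 4-hydroxybenzaldehyde
Product: 10, 4-(TBSO)benzaldehyde
Conditions: TBSCl, imidazole, DMF, rt
Reagents that add atoms: tert-butyldimethylsilyl chloride, CC(C)(C)[Si](C)(C)Cl
Why: Standard phenol silylation gives the same protecting group as on the catechol, so one final deprotection removes all three.

**Step 9**
Reactants: 10, 4-(TBSO)benzaldehyde
Product: 11, tert-butyldimethyl(4-vinylphenoxy)silane [4-(TBSO)styrene]
Conditions: Ph3PCH3Br, n-BuLi, THF, 0 °C → rt
Reagents that add atoms: methyltriphenylphosphonium bromide, C[P+](c1ccccc1)(c1ccccc1)c1ccccc1.[Br-]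
Why: Wittig methylenation of a non-enolisable aryl aldehyde is clean and tolerates the aryl silyl ether.

**Step 10**
Reactants: 8, the (S)-alkenyl acetate; 11, 4-(TBSO)styrene (3 eq)
Product: 12, (3S,6E)-1-[3,4-bis(TBSO)phenyl]-7-[4-(TBSO)phenyl]hept-6-en-3-yl acetate
Conditions: Grubbs II (5 mol%), CH2Cl2, 40 °C, Ar sparge
Reagents that add atoms: none (11 supplies the ArCH= unit; ethylene is lost)
Why: Olefin cross-metathesis between a terminal alkene and a slowly homodimerising styrene gives the thermodynamically favoured (E)-styrene; the acetate, silyl ethers and remote stereocentre are inert.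

**Step 11**
Reactants: 12, the tris-TBS acetate
Product: 13, (3S,6E)-1-(3,4-dihydroxyphenyl)-7-(4-hydroxyphenyl)hept-6-en-3-yl acetate (target)
Conditions: TBAF (3.6 eq)/AcOH (4 eq), THF, 0 °C → rt, under Ar
Reagents that add atoms: none
Why: Fluoride desilylation cleaves aryl TBS ethers rapidly, and AcOH buffering keeps the phenols protonated so the secondary acetate, the (E)-alkene, the stereocentre and the oxidation-prone catechol survive.

## Compound list

1 | 3-(3,4-dihydroxyphenyl)propanoic acid | OC(=O)CCc1ccc(O)c(O)c1 | starting material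
2 | 3-[3,4-bis(TBSO)phenyl]propanoic acid | OC(=O)CCc1ccc(O[Si](C)(C)C(C)(C)C)c(O[Si](C)(C)C(C)(C)C)c1 | intermediate
3 | 3-[3,4-bis(TBSO)phenyl]-N-methoxy-N-methylpropanamide | CON(C)C(=O)CCc1ccc(O[Si](C)(C)C(C)(C)C)c(O[Si](C)(C)C(C)(C)C)c1 | intermediate
4 | 4-[3,4-bis(TBSO)phenyl]-1-chlorobutan-2-one | ClCC(=O)CCc1ccc(O[Si](C)(C)C(C)(C)C)c(O[Si](C)(C)C(C)(C)C)c1 | intermediate
5 | (2R)-4-[3,4-bis(TBSO)phenyl]-1-chlorobutan-2-ol | O[C@@H](CCl)CCc1ccc(O[Si](C)(C)C(C)(C)C)c(O[Si](C)(C)C(C)(C)C)c1 | intermediate
6 | (2R)-2-{2-[3,4-bis(TBSO)phenyl]ethyl}oxirane | C1O[C@@H]1CCc2ccc(O[Si](C)(C)C(C)(C)C)c(O[Si](C)(C)C(C)(C)C)c2 | intermediate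
7 | (3S)-1-[3,4-bis(TBSO)phenyl]hept-6-en-3-ol | O[C@@H](CCC=C)CCc1ccc(O[Si](C)(C)C(C)(C)C)c(O[Si](C)(C)C(C)(C)C)c1 | intermediate
8 | (3S)-1-[3,4-bis(TBSO)phenyl]hept-6-en-3-yl acetate | CC(=O)O[C@@H](CCC=C)CCc1ccc(O[Si](C)(C)C(C)(C)C)c(O[Si](C)(C)C(C)(C)C)c1 | intermediate
9 | 4-hydroxybenzaldehyde | O=Cc1ccc(O)cc1 | starting material
10 | 4-(TBSO)benzaldehyde | O=Cc1ccc(O[Si](C)(C)C(C)(C)C)cc1 | intermediate
11 | tert-butyldimethyl(4-vinylphenoxy)silane | C=Cc1ccc(O[Si](C)(C)C(C)(C)C)cc1 | intermediate
12 | (3S,6E)-1-[3,4-bis(TBSO)phenyl]-7-[4-(TBSO)phenyl]hept-6-en-3-yl acetate | CC(=O)O[C@@H](CC/C=C/c1ccc(O[Si](C)(C)C(C)(C)C)cc1)CCc1ccc(O[Si](C)(C)C(C)(C)C)c(O[Si](C)(C)C(C)(C)C)c1 | intermediate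
13 | (3S,6E)-1-(3,4-dihydroxyphenyl)-7-(4-hydroxyphenyl)hept-6-en-3-yl acetate | CC(=O)O[C@@H](CC/C=C/c1ccc(O)cc1)CCc1ccc(O)c(O)c1 | target

## Summary

Total step count: 11.
Longest linear sequence: 9 steps (steps 1–7, 10, 11); steps 8–9 form a two-step side branch.

Steps most likely to fail:

1. **Step 4 (ketoreductase reduction).** The very lipophilic bis-silyl substrate may be poorly accepted or poorly dispersed. Fallback: reduce 4 with NaBH4 to racemic 5 and resolve it by lipase-catalysed transesterification with vinyl acetate. By Kazlauskas' rule the lipase should acylate (S)-5 and leave the required (R)-5 (≤50% yield), which re-enters at step 5.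
2. **Step 10 (cross-metathesis).** Homodimerisation, alkene migration or incomplete E-selectivity could lower the yield. Fallback: protect 7 as its TES ether, cleave the terminal alkene (OsO4/NaIO4) to the C6 aldehyde, and build the styrene by Julia–Kocienski olefination with the 1-phenyl-1H-tetrazol-5-yl sulfone derived from 4-(TBSO)benzyl alcohol. Then remove TES and acetylate.
3. **Step 11 (final desilylation).** The acetate could be lost or the free catechol could oxidise. Fallback: run the metathesis on alcohol 7, desilylate to the tetraol, peracetylate (Ac2O/pyridine), and use a lipase (e.g. Candida antarctica lipase B, n-BuOH, MTBE) to alcoholyse the three aryl acetates selectively, leaving the hindered secondary alkyl acetate.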